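The target is disconnected at the tertiary C8–O bond of its bridged δ-lactone. The feature used is the lactone ring O–C2(=O)–C1–C10–C9–C8, which spans C8 and C10 of ring B: with the oxygen removed it is the five-membered ketone ring of a bicyclo[3.2.1]octan-6-one in which fully substituted C8 is bonded to C2. A late Baeyer–Villiger oxidation inserts the oxygen by migration of C8 with retention, giving the 2-oxabicyclo[3.3.1]nonan-3-one and the C8–O stereocenter in one operation. The precursor carries the C11 aldehyde as a dioxolane, C6–OH as a triethylsilyl ether and C3O2H as a benzyl ester, so that the ketone is the only oxidisable group.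

Key step: step 10

Atom labels used throughout: lactone O–C2(=O)–C1–C10(CH3)–C9–C8(CH3); ring B C10–C5–C6–C7–C8–C9; acid arm C5–C4(CH3)2–C3; side chain C9–C11–C12–C13(CH3)–C14=C15. In these labels the target is 5R,6R,8S,9S,10R,11S,13R. "Exo" means the face of ring B on the side of the one-carbon bridge C9; "endo" means the side of the C1–C2 bridge.

Assumption: the absolute sense of induction of the two chiral boron catalysts (steps 3 and 13) is taken from their accepted transition-state models; should either prove opposite, the mirror-image catalyst is used.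

Step 1
Reactants: 1 2,3-dimethylfuran
Product: 2 (Z)-3-methyl-4-oxopent-2-enal (formyl C11, alkene C9=C8, acetyl C2/C1; formyl cis to acetyl)
Conditions: dimethyldioxirane (1.05 equiv), acetone/CH2Cl2, −20 → 0 °C; used at once as a cold solution
Reagents that add atoms: dimethyldioxirane, CC1(C)OO1
Why: Oxidative ring opening of a furan by a dioxirane (epoxidation, then opening to the 1,4-dicarbonyl) is the standard entry to cis-enediones, so the ring geometry delivers acetyl and formyl cis on the future C8=C9 bond.

Step 2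
Reactants: 3 (E)-pent-3-en-2-one
Product: 4 (E)-2-(triisopropylsilyloxy)penta-1,3-diene
Conditions: i-Pr3SiOTf, Et3N, CH2Cl2, 0 °C
Reagents that add atoms: triisopropylsilyl trifluoromethanesulfonate, CC(C)[Si](OS(=O)(=O)C(F)(F)F)(C(C)C)C(C)C
Why: Soft enolisation of the enone at its methyl group with a silyl triflate and amine gives the cross-conjugated silyl dienol ether without touching the E alkene.

Step 3
Reactants: 2 (Z)-3-methyl-4-oxopent-2-enal; 4 (E)-2-(triisopropylsilyloxy)penta-1,3-diene
Product: 5 6-acetyl-2,6-dimethyl-4-(triisopropylsilyloxy)cyclohex-3-ene-1-carbaldehyde (ring B; formyl on C9 cis to acetyl on C8 and cis to the C10 methyl; silyl enol ether C5=C6)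
Conditions: (S)-3,3-diphenyl-1-(2-methylphenyl)tetrahydro-1H,3H-pyrrolo[1,2-c][1,3,2]oxazaborole protonated with Tf2NH (20 mol%), CH2Cl2, −78 °C; crude product used directly
Reagents that add atoms: none
Why: Catalytic enantioselective Diels–Alder reaction in which the cationic oxazaborolidine binds the formyl group, so the nucleophilic diene terminus C7 bonds to C8 (β to the activated aldehyde) and C10 to C9; the Z dienophile transfers its geometry into the cis relation of the C8 acetyl and C9 formyl groups, and the catalyst's aryl group screens one face of C8=C9 and so sets the absolute configuration of quaternary C8 (C10 is erased in step 5).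

Step 4
Reactants: 5 cycloadduct aldehyde
Product: 6 1-[2-(1,3-dioxolan-2-yl)-1,3-dimethyl-5-(triisopropylsilyloxy)cyclohex-4-en-1-yl]ethan-1-one (C11 dioxolane, configuration as in 5)
Conditions: Me3SiOCH2CH2OSiMe3, Me3SiOTf (5 mol%), CH2Cl2, −78 °C
Reagents that add atoms: 1,2-bis(trimethylsilyloxy)ethane, C[Si](C)(C)OCCO[Si](C)(C)C
Why: Silyl-triflate-catalysed acetalisation with the bis-silyl glycol at −78 °C is selective for an aldehyde over a hindered methyl ketone and spares the bulky silyl enol ether; the dioxolane is chosen because methanol would close the cis γ-keto aldehyde to a cyclic bis-acetal, and the epimerisable C9 center is protected before any handling.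

Step 5
Reactants: 6 dioxolane silyl enol ether
Product: 7 5-acetyl-4-(1,3-dioxolan-2-yl)-3,5-dimethylcyclohex-2-en-1-one (enone C6(=O)–C5=C10; C9 dioxolanyl cis to C8 acetyl)
Conditions: Pd(OAc)2 (1.1 equiv), MeCN, 40 °C
Reagents that add atoms: none
Why: Saegusa–Ito oxidation, in which the regiodefined silyl enol ether places palladium on C5 and β-hydride elimination of C10–H can only give the C5=C10 enone, deleting the C10 stereocenter and leaving acetal and methyl ketone untouched.

Step 6
Reactants: 7 enone
Product: 9 8-(1,3-dioxolan-2-yl)-1,5-dimethyl-3-(trimethylsilyloxy)bicyclo[3.2.1]oct-2-en-6-one (C1–C10 bond formed; enol ether C5=C6; dioxolanyl on C9 syn to the C1–C2 bridge), via lithium enolate 8 (not isolated)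
Conditions: LiN(i-Pr)2 (1.05 equiv), THF, −78 → 0 °C; then Me3SiCl, −78 °C; non-aqueous work-up
Reagents that add atoms: chlorotrimethylsilane, C[Si](C)(C)Cl
Why: Intramolecular Michael addition (5-exo-trig) of the acetyl enolate, in which C1 reaches C10 only from the face that carries the axial acetyl group, so the cis-bridged bicyclo[3.2.1]octane closes and quaternary C10 is set by C8; the competing 1,2-addition to C6 is reversible, and silylation of the lithium enolate in a medium without proton donors fixes the enol ether at C5=C6 and so marks C5 against C7.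

Step 7
Reactants: 9 bicyclic silyl enol ether; 10 benzyl 2-bromo-2-methylpropanoate
Product: 12 benzyl 2-[8-(1,3-dioxolan-2-yl)-1,5-dimethyl-3,6-dioxobicyclo[3.2.1]octan-2-yl]-2-methylpropanoate (arm on C5 endo and equatorial), via exo-C5 epimer 11 (not isolated)
Conditions: fac-Ir(ppy)3 (1 mol%), MeCN, blue LEDs, rt; then DBU, toluene, 60 °C
Reagents that add atoms: none
Why: Photoredox radical alkylation of a silyl enol ether by a tertiary α-bromo ester (reduction of the C–Br bond, addition of the electrophilic radical to C5, oxidation and loss of the silyl group) forms C5–C4 only at the marked carbon; the radical should enter from the exo face, and DBU then equilibrates C5 through its enol to the equatorial endo epimer, which avoids the 1,3-diaxial contacts of the axial arm.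

Step 8
Reactants: 12 diketone ester
Product: 13 benzyl 2-[8-(1,3-dioxolan-2-yl)-3-hydroxy-1,5-dimethyl-6-oxobicyclo[3.2.1]octan-2-yl]-2-methylpropanoate (C6–OH endo and axial, cis to the C5 arm)
Conditions: LiBH(s-Bu)3 (1.1 equiv), THF, −78 °C; AcOH quench at −78 °C
Reagents that add atoms: none
Why: Bulky-hydride reduction in which the reagent reaches the C6 ketone from the open exo face, away from the C1–C2 bridge, giving the axial alcohol, while the C2 ketone (quaternary C8 on one side, both faces screened) is left; the cold acidic quench keeps the alkoxide from lactonising onto the neighbouring ester.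

Step 9
Reactants: 13 hydroxy ketone
Product: 14 benzyl 2-[8-(1,3-dioxolan-2-yl)-1,5-dimethyl-6-oxo-3-(triethylsilyloxy)bicyclo[3.2.1]octan-2-yl]-2-methylpropanoate (bicyclo[3.2.1]octan-6-one precursor of the key step)
Conditions: Et3SiOTf (1.2 equiv), 2,6-lutidine, CH2Cl2, −78 °C
Reagents that add atoms: triethylsilyl trifluoromethanesulfonate, CC[Si](CC)(CC)OS(=O)(=O)C(F)(F)F
Why: Silylation of a hindered secondary alcohol by a silyl triflate is fast at −78 °C, a temperature at which the dioxolane is not activated by the same reagent.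

Step 10
Reactants: 14 bicyclo[3.2.1]octan-6-one
Product: 15 benzyl 2-[9-(1,3-dioxolan-2-yl)-1,5-dimethyl-3-oxo-7-(triethylsilyloxy)-2-oxabicyclo[3.3.1]nonan-6-yl]-2-methylpropanoate (lactone C2(=O)–O–C8)
Conditions: mCPBA (3 equiv), NaHCO3, CH2Cl2, 0 °C → rt, extended time
Reagents that add atoms: 3-chloroperoxybenzoic acid, O=C(OO)c1cccc(Cl)c1
Why: Baeyer–Villiger oxidation: the peracid adds to the C2 carbonyl to give the peroxy hemiketal (Criegee intermediate), which collapses with 1,2-shift of C8 from C2 to oxygen and loss of 3-chlorobenzoate. The closest known cases are oxidations of camphor-type ketones and bicyclo[3.2.1]octan-6-ones, in which the substituted bridgehead carbon migrates. The six-membered lactone ring is not closed by cyclisation but grows out of the five-membered ketone ring by insertion of one oxygen, so no exo or endo mode of closure applies. The one new stereocenter, C8–O, is controlled by the retention that is intrinsic to the migrating carbon and therefore copies the C8–C2 configuration set in step 3. Regioselectivity rests on the higher migratory aptitude of fully substituted C8 over primary C1; chemoselectivity is secured by the substrate, which has no alkene, free hydroxyl or aldehyde and carries only buffer-stable dioxolane, silyl ether and benzyl ester groups. The carbonyl is screened by the C9 dioxolanyl group on its exo face and by the axial C6 silyl ether on its endo face, so slow conversion is expected and is the main risk of the route.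

Step 11
Reactants: 15 benzyl ester lactone
Product: 17 prop-2-enyl 2-[9-(1,3-dioxolan-2-yl)-1,5-dimethyl-3-oxo-7-(triethylsilyloxy)-2-oxabicyclo[3.3.1]nonan-6-yl]-2-methylpropanoate, via carboxylic acid 16 (not isolated)
Conditions: H2 (1 atm), Pd/C (palladium on carbon), EtOAc, rt; filter, concentrate; then allyl bromide, K2CO3, DMF, rt
Reagents that add atoms: allyl bromide, C=CCBr
Why: Hydrogenolysis of the benzyl ester and O-alkylation of the carboxylate exchange the peracid-proof benzyl group for an allyl group while the molecule still has no alkene, so that the acid can later be freed under neutral conditions beside the vinyl group.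

Step 12
Reactants: 17 allyl ester lactone
Product: 18 prop-2-enyl 2-[9-formyl-1,5-dimethyl-3-oxo-7-(triethylsilyloxy)-2-oxabicyclo[3.3.1]nonan-6-yl]-2-methylpropanoate (C11 aldehyde)
Conditions: Et3SiOTf, 2,4,6-collidine, CH2Cl2, 0 °C; then H2O
Reagents that add atoms: water, O
Why: Non-acidic acetal cleavage in which the silyl triflate opens the dioxolane to a collidinium adduct that water hydrolyses to the aldehyde, so the triethylsilyl ether, lactone and allyl ester are kept.

Step 13
Reactants: 18 aldehyde; 19 2-(trimethylsilyloxy)buta-1,3-diene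
Product: 21 prop-2-enyl 2-[9-[(1S)-1-hydroxy-3-oxopent-4-enyl]-1,5-dimethyl-3-oxo-7-(triethylsilyloxy)-2-oxabicyclo[3.3.1]nonan-6-yl]-2-methylpropanoate, via trimethylsilyl ether 20 (not isolated)
Conditions: (R)-2-butyl-4-(1H-indol-3-ylmethyl)-3-(4-methylphenylsulfonyl)-1,3,2-oxazaborolidin-5-one (20–40 mol%), EtCN, −78 °C; then aq. citric acid, THF, 0 °C
Reagents that add atoms: none
Why: Enantioselective Mukaiyama aldol addition of a methyl-ketone enol silane, in which the chiral boron Lewis acid binds the aldehyde and screens one face, so C11 is set by the catalyst (the two flanking quaternary carbons give little substrate bias) and the vinyl ketone needed for step 14 is obtained without a basic step.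

Step 14
Reactants: 21 β-hydroxy vinyl ketone
Product: 22 prop-2-enyl 2-[9-[(1S,3R)-1,3-dihydroxy-3-methylpent-4-enyl]-1,5-dimethyl-3-oxo-7-(triethylsilyloxy)-2-oxabicyclo[3.3.1]nonan-6-yl]-2-methylpropanoate
Conditions: MeMgBr (3 equiv), CH2Cl2/Et2O, −78 °C; aq. NH4Cl at −78 °C
Reagents that add atoms: methylmagnesium bromide, C[Mg]Br
Why: Chelation-controlled Grignard 1,2-addition to a β-hydroxy ketone, in which the magnesium alkoxide of C11–OH ties the C13 carbonyl into a six-membered chelate and methyl adds axially, trans to the C11 substituent, so the vinyl group ends in the chain of a syn-1,3-diol (13R); at −78 °C the doubly screened lactone and the neopentyl-type ester do not react.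

Step 15
Reactants: 22 silyl ether diol
Product: 23 prop-2-enyl 2-[9-[(1S,3R)-1,3-dihydroxy-3-methylpent-4-enyl]-7-hydroxy-1,5-dimethyl-3-oxo-2-oxabicyclo[3.3.1]nonan-6-yl]-2-methylpropanoate
Conditions: HF·pyridine, pyridine, THF, 0 °C
Reagents that add atoms: none
Why: Fluoride-mediated cleavage of the triethylsilyl ether under pyridine-buffered conditions, which are too mild to lactonise the hydroxy ester or to ionise the tertiary allylic alcohol.

Step 16
Reactants: 23 triol allyl ester
Product: 24 CNP0297019.1, 2-[9-[(1S,3R)-1,3-dihydroxy-3-methylpent-4-enyl]-7-hydroxy-1,5-dimethyl-3-oxo-2-oxabicyclo[3.3.1]nonan-6-yl]-2-methylpropanoic acid (5R,6R,8S,9S,10R,11S,13R)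
Conditions: Pd(PPh3)4 (5 mol%), morpholine, THF, rt; work-up with cold pH 5 phosphate buffer
Reagents that add atoms: none
Why: Tsuji–Trost deallylation, in which zerovalent palladium ionises the allyl ester and morpholine takes up the allyl group, frees the acid without acid or base, so the γ-hydroxy acid is not pushed towards lactonisation or lactone exchange.

Compound list
1 | 2,3-dimethylfuran | Cc1occc1C | starting material
2 | (Z)-3-methyl-4-oxopent-2-enal | CC(=O)/C(C)=C\C=O | intermediate
3 | (E)-pent-3-en-2-one | C/C=C/C(C)=O | starting material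
4 | (E)-2-(triisopropylsilyloxy)penta-1,3-diene | C=C(O[Si](C(C)C)(C(C)C)C(C)C)/C=C/C | intermediate
5 | 6-acetyl-2,6-dimethyl-4-(triisopropylsilyloxy)cyclohex-3-ene-1-carbaldehyde, formyl cis to acetyl and to the C10 methyl | O=C[C@@H]1[C@H](C)C=C(O[Si](C(C)C)(C(C)C)C(C)C)C[C@]1(C)C(C)=O | intermediate
6 | 1-[2-(1,3-dioxolan-2-yl)-1,3-dimethyl-5-(triisopropylsilyloxy)cyclohex-4-en-1-yl]ethan-1-one | O1CCOC1[C@@H]2[C@H](C)C=C(O[Si](C(C)C)(C(C)C)C(C)C)C[C@]2(C)C(C)=O | intermediate
7 | 5-acetyl-4-(1,3-dioxolan-2-yl)-3,5-dimethylcyclohex-2-en-1-one, dioxolanyl cis to acetyl | O1CCOC1[C@@H]2C(C)=CC(=O)C[C@]2(C)C(C)=O | intermediate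
8 | lithium enolate (C5=C6–OLi) of the bicyclo[3.2.1]octane-3,6-dione | O1CCOC1[C@@H]2[C@]3(C)CC(=O)[C@@]2(C)CC([O-])=C3.[Li+] | intermediate (not isolated)
9 | 8-(1,3-dioxolan-2-yl)-1,5-dimethyl-3-(trimethylsilyloxy)bicyclo[3.2.1]oct-2-en-6-one | O1CCOC1[C@@H]2[C@]3(C)CC(=O)[C@@]2(C)CC(O[Si](C)(C)C)=C3 | intermediate
10 | benzyl 2-bromo-2-methylpropanoate | CC(C)(Br)C(=O)OCc1ccccc1 | starting material
11 | C5 epimer of 12 (arm exo, axial) | O1CCOC1[C@@H]2[C@]3(C)CC(=O)[C@@]2(C)CC(=O)[C@@H]3C(C)(C)C(=O)OCc4ccccc4 | intermediate (not isolated)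
12 | benzyl 2-[8-(1,3-dioxolan-2-yl)-1,5-dimethyl-3,6-dioxobicyclo[3.2.1]octan-2-yl]-2-methylpropanoate (arm endo) | O1CCOC1[C@@H]2[C@]3(C)CC(=O)[C@@]2(C)CC(=O)[C@H]3C(C)(C)C(=O)OCc4ccccc4 | intermediate
13 | benzyl 2-[8-(1,3-dioxolan-2-yl)-3-hydroxy-1,5-dimethyl-6-oxobicyclo[3.2.1]octan-2-yl]-2-methylpropanoate (OH endo) | O1CCOC1[C@@H]2[C@]3(C)CC(=O)[C@@]2(C)C[C@@H](O)[C@H]3C(C)(C)C(=O)OCc4ccccc4 | intermediate
14 | benzyl 2-[8-(1,3-dioxolan-2-yl)-1,5-dimethyl-6-oxo-3-(triethylsilyloxy)bicyclo[3.2.1]octan-2-yl]-2-methylpropanoate | O1CCOC1[C@@H]2[C@]3(C)CC(=O)[C@@]2(C)C[C@@H](O[Si](CC)(CC)CC)[C@H]3C(C)(C)C(=O)OCc4ccccc4 | intermediate (key-step precursor)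
15 | benzyl 2-[9-(1,3-dioxolan-2-yl)-1,5-dimethyl-3-oxo-7-(triethylsilyloxy)-2-oxabicyclo[3.3.1]nonan-6-yl]-2-methylpropanoate | O1CCOC1[C@@H]2[C@]3(C)CC(=O)O[C@@]2(C)C[C@@H](O[Si](CC)(CC)CC)[C@H]3C(C)(C)C(=O)OCc4ccccc4 | intermediate (key-step product)
16 | 2-[9-(1,3-dioxolan-2-yl)-1,5-dimethyl-3-oxo-7-(triethylsilyloxy)-2-oxabicyclo[3.3.1]nonan-6-yl]-2-methylpropanoic acid | O1CCOC1[C@@H]2[C@]3(C)CC(=O)O[C@@]2(C)C[C@@H](O[Si](CC)(CC)CC)[C@H]3C(C)(C)C(=O)O | intermediate (not isolated)
17 | prop-2-enyl ester of 16 | O1CCOC1[C@@H]2[C@]3(C)CC(=O)O[C@@]2(C)C[C@@H](O[Si](CC)(CC)CC)[C@H]3C(C)(C)C(=O)OCC=C | intermediate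
18 | prop-2-enyl 2-[9-formyl-1,5-dimethyl-3-oxo-7-(triethylsilyloxy)-2-oxabicyclo[3.3.1]nonan-6-yl]-2-methylpropanoate | O=C[C@@H]1[C@]2(C)CC(=O)O[C@@]1(C)C[C@@H](O[Si](CC)(CC)CC)[C@H]2C(C)(C)C(=O)OCC=C | intermediate
19 | 2-(trimethylsilyloxy)buta-1,3-diene | C=CC(=C)O[Si](C)(C)C | starting material
20 | C11 trimethylsilyl ether of 21 | C=CC(=O)C[C@H](O[Si](C)(C)C)[C@@H]1[C@]2(C)CC(=O)O[C@@]1(C)C[C@@H](O[Si](CC)(CC)CC)[C@H]2C(C)(C)C(=O)OCC=C | intermediate (not isolated)
21 | prop-2-enyl 2-[9-[(1S)-1-hydroxy-3-oxopent-4-enyl]-1,5-dimethyl-3-oxo-7-(triethylsilyloxy)-2-oxabicyclo[3.3.1]nonan-6-yl]-2-methylpropanoate | C=CC(=O)C[C@H](O)[C@@H]1[C@]2(C)CC(=O)O[C@@]1(C)C[C@@H](O[Si](CC)(CC)CC)[C@H]2C(C)(C)C(=O)OCC=C | intermediate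
22 | prop-2-enyl 2-[9-[(1S,3R)-1,3-dihydroxy-3-methylpent-4-enyl]-1,5-dimethyl-3-oxo-7-(triethylsilyloxy)-2-oxabicyclo[3.3.1]nonan-6-yl]-2-methylpropanoate | C=C[C@](C)(O)C[C@H](O)[C@@H]1[C@]2(C)CC(=O)O[C@@]1(C)C[C@@H](O[Si](CC)(CC)CC)[C@H]2C(C)(C)C(=O)OCC=C | intermediate
23 | prop-2-enyl 2-[9-[(1S,3R)-1,3-dihydroxy-3-methylpent-4-enyl]-7-hydroxy-1,5-dimethyl-3-oxo-2-oxabicyclo[3.3.1]nonan-6-yl]-2-methylpropanoate | C=C[C@](C)(O)C[C@H](O)[C@@H]1[C@]2(C)CC(=O)O[C@@]1(C)C[C@@H](O)[C@H]2C(C)(C)C(=O)OCC=C | intermediate
24 | CNP0297019.1 | C=C[C@](C)(O)C[C@H](O)[C@@H]1[C@]2(C)CC(=O)O[C@@]1(C)C[C@@H](O)[C@H]2C(C)(C)C(=O)O | target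

Total step count: 16. Longest linear sequence: 15 steps (steps 1 and 3–16, from 1 to 24; step 2 makes diene 4 on a side branch).

Steps most likely to fail

Step 10. The peracid may add too slowly to the C2 carbonyl, which is screened on both faces, and forcing the reaction may erode the dioxolane or the silyl ether. Fallback from 14 to 15 without a peracid: irradiation of 14 at about 300 nm in aqueous THF should cleave the C2–C8 bond (Norrish α-cleavage on the more substituted side). The acyl–alkyl biradical recloses through oxygen to an oxacarbene, which water traps as lactol F1. The C1–C10 tether lets the acyl group return only to the original face of C8, so configuration is retained. Oxidation of lactol F1 with PhI(OAc)2 and catalytic TEMPO then gives 15.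

Step 7. Addition of the tertiary radical to C5, which lies next to quaternary C10, may be slower than reduction or dimerisation of the radical and hydrolysis of the enol ether, or the later equilibration at C5 may stall. Fallback from 9 to 12 with reversed polarity: N-bromosuccinimide (THF, −78 °C) converts 9 into bromo ketone F2 with the regiochemistry of the enol ether. Under the same photoredox conditions the C5 radical from F2 adds to the unhindered Me2C= terminus of ketene silyl acetal F3, made from benzyl 2-methylpropanoate with LiN(i-Pr)2 and Me3SiCl. Oxidation and desilylation give 11, which DBU equilibrates to 12.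

Step 3. The catalyst may give poor enantiofacial or regiochemical control with this keto aldehyde, or the dienophile may isomerise from Z to E before it reacts. Fallback from 2 and 4 to 5 by resolution: cycloaddition promoted by Me2AlCl (CH2Cl2, −78 °C), which also binds the formyl group, gives racemic cycloadduct F4. Condensation of F4 with (1S,2S)-N,N′-dimethyl-1,2-diphenylethane-1,2-diamine (Et2O, molecular sieves) gives two diastereomeric aminals. The one from the wanted enantiomer, aminal F5, is separated by chromatography or crystallisation and cleaved with cold dilute aqueous acid in a two-phase system to give 5.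

Further compounds
F1 | step 10 | benzyl 2-[9-(1,3-dioxolan-2-yl)-3-hydroxy-1,5-dimethyl-7-(triethylsilyloxy)-2-oxabicyclo[3.3.1]nonan-6-yl]-2-methylpropanoate (lactol, both C2 epimers) | O1CCOC1[C@@H]2[C@]3(C)CC(O)O[C@@]2(C)C[C@@H](O[Si](CC)(CC)CC)[C@H]3C(C)(C)C(=O)OCc4ccccc4
F2 | step 7 | 2-bromo-8-(1,3-dioxolan-2-yl)-1,5-dimethylbicyclo[3.2.1]octane-3,6-dione (bromine on C5, exo) | O1CCOC1[C@@H]2[C@]3(C)CC(=O)[C@@]2(C)CC(=O)[C@@H]3Br
F3 | step 7 | [1-(benzyloxy)-2-methylprop-1-enyl]oxy-trimethylsilane | CC(C)=C(OCc1ccccc1)O[Si](C)(C)C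
F4 | step 3 | racemic 5 (both enantiomers) | O=C[C@@H]1[C@H](C)C=C(O[Si](C(C)C)(C(C)C)C(C)C)C[C@]1(C)C(C)=O.O=C[C@H]1[C@@H](C)C=C(O[Si](C(C)C)(C(C)C)C(C)C)C[C@@]1(C)C(C)=O
F5 | step 3 | (4S,5S)-1,3-dimethyl-4,5-diphenylimidazolidine aminal of 5 | CN1[C@@H](c2ccccc2)[C@H](c2ccccc2)N(C)C1[C@@H]3[C@H](C)C=C(O[Si](C(C)C)(C(C)C)C(C)C)C[C@]3(C)C(C)=O
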